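Time comes first in my reply: the flasks are read at 80 min and again at 5.0 h. You ask for a quick number, and your hunch is that north leads, since it holds the most substrate.

| flask | substrate | coupling partner | remark | time |
|---|---|---|---|---|
| maple | 1 M | 0.36 M | run made earlier |  |
| larch | 1 M | 2 M | run made earlier |  |
| alder | 1.3 M | 1.3 M | run made earlier |  |
| south-east | 1.5 M | 0.800 M |  | 80 min |
| north-west | 0.50 M | 0.600 M |  | 80 min |
| south-west | 1.5 M | 0.600 M |  | 80 min |
| east | 1.0 M | 1.30 M |  | 80 min |
| north-east | 0.30 M | 0.300 M |  | 80 min |
| north | 3.0 M | 0.800 M |  | 80 min |

- maple (time / min: target / %): 6.00: 0.5; 10.0: 0; 15.0: 0; 25.0: 0.3; 30.0: 0; 50.0: 1.1; 80.0: 3.9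
- larch (time / min: target / %): 12.0: 3.6; 25.0: 58.9; 30.0: 79.5; 50.0: 99.1; 60.0: 100.2; 80.0: 100.2
- alder (time / min: target / %): 6.00: 0; 12.0: 1.4; 25.0: 25.4; 40.0: 70.4; 80.0: 91.8

(readings scatter by 0.5 percentage points)

1. the flasks put in order of amount of target, in percent of the substrate charged, best first, at 80 min (south-east / north-west / south-west / east / north-east / north)
2. the same order at 5.0 h (south-east / north-west / south-west / east / north-east / north)
3. the amount of target, in percent of the substrate charged of the flask you put first, at 80 min
4. the amount of target, in percent of the substrate charged of the flask you put last, at 80 min

- the numbers in the tables scatter by 0.5 percentage points (one standard deviation)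

The earlier runs start low and then climb. That shape points to autocatalysis, so I take target as the concentration that sets the order of the rate. While substrate and partner stay near their charges, I treat growth as pseudo-first-order in target, with a steady doubling of its fraction of the charge; this is my approximation, and it leaves aside whatever forms the first target. My carried quantity is the doubling time: ln 2 over the growth constant, with that constant taken as proportional to the product of the two charges. I read the constant from the alder run, which goes from 1.4 % at 12.0 min to 25.4 % at 25.0 min:

growth constant, alder: 0.223 min⁻¹

doubling time, north: 2.19 min

doubling time, east: 4.04 min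

doubling time, north-west: 17.5 min

doubling time, north-east: 58.4 min

Your north doubles faster than east. But if each target takes one partner, north's partner covers 26.7 % of its substrate, while east's covers 130 %. So I put east above north. North-east gets 1.37 doublings by 80 min, and east gets 19.8, so I put north-east last.

The forecast, made from the same runs, gives east > south-east > south-west > north > north-west > north-east at 80 min and east > north-west > south-east > south-west > north > north-east at 5.0 h, with 93 % for east and 0.6 % for north-east. It starts from the same reading: “The yield curves are sigmoidal, which suggests autocatalysis”. Its constant, 0.14, differs from the 0.132 my alder pair gives.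

East reads 96.3 % at 80 min and north-east 0.355 %, in the order east > south-east > south-west > north > north-west > north-east; at 5.0 h the order is east > north-west > south-east > south-west > north > north-east.

    substrate + coupling partner + target → 2 target (k = 0.224 L² mol⁻² min⁻¹)
    substrate + coupling partner → target (k = 1.00 × 10⁻⁴ L mol⁻¹ min⁻¹)
    coupling partner ⇌ dormant form (K = 0.330, k = 0.128 min⁻¹)

North-east still holds 89 % of its substrate at 5.0 h, beside 11.1 % target. Between 80 min and 5.0 h the target in north-east doubles on average every 44.3 min, shorter than my 58.4 min. North-west, reckoned at 17.5 min, goes from 0.601 % at 40.0 min to 4.74 % at 80.0 min, a doubling every 13.4 min.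

The data are calculated on assumed constants; the scatter is artificial.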